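We plan the next flask.

| flask | substrate | salt in the second phase | spent carrier | remark | time | volume of the second phase over the first |
|---|---|---|---|---|---|---|
| delta | 0.23 M | 0.46 M | 21 mM | run made earlier |  |  |
| alpha | 0.23 M | 0.46 M | 48 mM | run made earlier |  |  |
| beta | 0.23 M | 0.23 M | 32 mM | run made earlier |  |  |
| flask | 0.23 M | 0.460 M | 32 mM |  | 8.0 min | 1.0 |

- delta (time / min: target / %, crystals / %): 1.50: 1.3, 0; 3.00: 4.0, 0.2; 5.00: 5.9, 1.2; 6.00: 7.6, 3.4
- alpha (time / min: target / %, crystals / %): 0.500: 0.4, 0; 1.33: 3.7, 0.2; 3.00: 8.3, 3.3; 6.00: 14.5, 9.3
- beta (time / min: target / %, crystals / %): 0.833: 1.0, 0; 2.50: 4.7, 0; 4.00: 5.9, 1.6; 6.00: 9.2, 4.4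

(scatter of a reading: 0.5 percentage points)

- amounts and yields of target count crystals too
- charges count per volume of the first phase; a concentration in a rate is the amount of a species over the volume of its own phase; every rate counts per litre of the first phase
- given per volume of solution although it is solid: crystals
- the earlier runs hold the two phases in the same ratio of volumes as the flask asked about

* target and crystals together at 8.0 min, in percent of the substrate charged
* concentration of target in solution at 8.0 min, in percent of saturation

Is the planned charge worth making, or should the salt change? We reckon it in steps.

1. The target column already counts the crystals, so it is the yield, and dissolved target is that column minus the crystals.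

2. The zero of our scale is strict proportion, with each mole of spent carrier charged working at one pace. From the last readings, target made per spent carrier charged per minute is 0.139 min⁻¹ in delta and 0.116 min⁻¹ in alpha, with 2.29 times the spent carrier. Their mean, 0.127 min⁻¹, a reading with the scatter of those readings, is our carrier turnover, the turnover frequency.

3. Beta, with half the salt and 32 mM of spent carrier, reads 0.110 min⁻¹, lower than the mean. Both settings differ from delta and alpha, but we keep the salt at 0.460 M.

4. Turnover times spent carrier charged times time, over substrate charged, puts target and crystals together in the flask at 14.2 %.

5. Dissolved target in alpha reads 5.00 % at 3.00 min and 5.20 % at 6.00 min while crystals grow, so for the flask we estimate about 100 % of saturation.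

The forecast differs from our reckoning: it gives 20.5 % and 300 %, from “Total product (target plus crystals) rises almost linearly”.

The flask gives 13.6 % of target and crystals together, and dissolved target at 104 % of saturation.

    spent carrier + salt in the second phase ⇌ fresh carrier + spent salt in the second phase (K = 0.440, k = 17.0 L mol⁻¹ min⁻¹)
    substrate + fresh carrier → target + spent carrier (k = 0.721 L mol⁻¹ min⁻¹)
    crystals ⇌ target, rate k3*(cs3 - [target]) while solid is left; crystals form when [target] > cs3 (solubility = 9.90 mM, k = 7.79 min⁻¹)

At 8.00 min, 9.09 % of the substrate charged stands as crystals, within 13.6 % of target. The turnover of this flask comes to 0.122 min⁻¹, against our 0.127 min⁻¹. The same charge read at 3.0 min holds 5.43 % of target and crystals together, where our turnover of 0.127 min⁻¹ puts 5.31 %.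

(All runs come from a simulation from invented constants, and the scatter is random.)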